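**Plan**

1. The benzene ring is numbered C1 (2-methylbutanoyl), C2 (OH), C3 (CH3), C4 (O-geranyl), C5 (acetyl), C6 (OH); O2, O4 and O6 are the oxygens on C2, C4 and C6.
2. Retrosynthetic cuts, in order: the C5 acetyl is traced back to a 1-ethoxyvinyl group, the O4–CH2 geranyl ether bond is cut, then the C5–C(vinyl) bond (cross-coupling of a C5 iodide), the C5–I bond, and last the C1–C(=O) bond (Friedel–Crafts).
3. Enabling feature: once C1 of 2-methylphloroglucinol is acylated, C5 is the only ring carbon left with hydrogen, so iodine and then the two-carbon unit can only enter there. While that unit is an enol ether and not a ketone, O4 (para to the C1 ketone) is the one oxygen without a carbonyl neighbour; a real C5 acetyl would put O2 and O4 each beside a ketone.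
4. Forward: acid chloride, C1 acylation, C5 iodination, triacetate, coupling with the 1-ethoxyvinyl stannane, acetate removal with O4 geranylation in one flask, enol ether hydrolysis. The pieces are joined in the order acyl, vinyl, geranyl, and no ring is formed.
5. The phenols are acetylated only for the coupling, so that no acidic OH meets the stannane or the enol ether. The geranyl ether is made after all palladium chemistry, because aryl allyl ethers ionise with zerovalent palladium.
6. Stereochemistry: the single stereocentre is bought as (R)-2-methylbutanoic acid and carried through conditions that should not enolise the ketone; the (E) alkene comes with geranyl bromide.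

Key step: step 5

Assumption: 2-methylphloroglucinol, (R)-2-methylbutanoic acid (enantiopure), the stannane and geranyl bromide are purchased, as are ethyl vinyl ether and geraniol named in the fallbacks.

**Route**

Step 1
Reactants: 1 (R)-2-methylbutanoic acid
Product: 2 (R)-2-methylbutanoyl chloride
Conditions: (COCl)2 (1.2 equiv), DMF (cat.), CH2Cl2, 0 °C → rt; excess reagent evaporated, used as a CH2Cl2 solution
Reagents that add atoms: oxalyl chloride, O=C(Cl)C(=O)Cl
Why: Acyl chloride formation through the chloroiminium (Vilsmeier-type) species from DMF and oxalyl chloride runs without base at or below room temperature, so the alpha stereocentre of the saturated acid should not be enolised.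

Step 2
Reactants: 2 (R)-2-methylbutanoyl chloride; 3 2-methylphloroglucinol
Product: 4 (R)-2-methyl-1-(2,4,6-trihydroxy-3-methylphenyl)butan-1-one
Conditions: AlCl3 (3.5 equiv), CH2Cl2/PhNO2, 0 °C → rt; ice/1 M HCl quench
Reagents that add atoms: none
Why: Friedel–Crafts C-acylation of the AlCl3-complexed phloroglucinol should give one regioisomer because the two unsubstituted ring carbons of 3 are equivalent, the first acyl group deactivates the ring against a second, and low temperature without amine base keeps ketene formation and enolisation at the stereocentre down.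

Step 3
Reactants: 4 (R)-2-methyl-1-(2,4,6-trihydroxy-3-methylphenyl)butan-1-one
Product: 5 (R)-1-(2,4,6-trihydroxy-3-iodo-5-methylphenyl)-2-methylbutan-1-one
Conditions: NIS (1.0 equiv), MeCN, 0 °C, dark
Reagents that add atoms: N-iodosuccinimide, O=C1CCC(=O)N1I
Why: Electrophilic aromatic iodination (SEAr) of a phloroglucinol nucleus is fast at 0 °C and can only take C5, the one ring carbon still bearing hydrogen, which is ortho to two hydroxyls and para to the third.

Step 4
Reactants: 5 (R)-1-(2,4,6-trihydroxy-3-iodo-5-methylphenyl)-2-methylbutan-1-one
Product: 6 2-iodo-4-methyl-6-[(2R)-2-methylbutanoyl]benzene-1,3,5-triyl triacetate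
Conditions: Ac2O (4 equiv), pyridine, DMAP (cat.), CH2Cl2, 0 °C → rt
Reagents that add atoms: acetic anhydride, CC(=O)OC(C)=O
Why: DMAP-catalysed O-acetylation should cap all three phenols, the two chelated ones included, so that no acidic OH remains to consume the stannane, reduce the C–I bond or protonate the enol ether made next, while pyridine is too weak a base to enolise the ketone.

Step 5
Reactants: 6 2-iodo-4-methyl-6-[(2R)-2-methylbutanoyl]benzene-1,3,5-triyl triacetate; 7 tributyl(1-ethoxyvinyl)stannane (1.5 equiv)
Product: 8 2-(1-ethoxyvinyl)-4-methyl-6-[(2R)-2-methylbutanoyl]benzene-1,3,5-triyl triacetate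
Conditions: Pd(PPh3)4 (5 mol %, zerovalent palladium), CuI (10 mol %), DMF, 70 °C, argon; chromatography on Et3N-deactivated silica
Reagents that add atoms: none
Why: Zerovalent palladium inserts into the C5–I bond of 6, CuI relays the 1-ethoxyvinyl group from tin via copper to the arylpalladium iodide, and reductive elimination forms the C5–C(1-ethoxyvinyl) bond. The closest known reaction type is the Migita–Kosugi–Stille coupling of aryl iodides with tributyl(1-ethoxyvinyl)stannane as an acetyl anion equivalent, run with the copper co-catalyst used for doubly ortho-substituted halides. No ring is closed and no stereocentre is created. Site selectivity needs no control, because 6 holds a single C–I bond at the only ring carbon that was free after acylation. Chemoselectivity rests on neutral, base-free conditions that should leave the aryl acetates, the ketone and its alpha stereocentre alone, and on the absence of any free phenol, so the stannane is not protonated and the enol ether should survive isolation on amine-treated silica. Because the two carbons arrive as an enol ether and not as a carbonyl, O4 remains the only oxygen without a ketone neighbour when the acetates are removed in step 6.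

Step 6
Reactants: 8 2-(1-ethoxyvinyl)-4-methyl-6-[(2R)-2-methylbutanoyl]benzene-1,3,5-triyl triacetate; 9 geranyl bromide
Product: 11 (R)-1-[4-{[(2E)-3,7-dimethylocta-2,6-dien-1-yl]oxy}-3-(1-ethoxyvinyl)-2,6-dihydroxy-5-methylphenyl]-2-methylbutan-1-one, via 1-ethoxyvinyl triol phenoxide 10 (not isolated)
Conditions: K2CO3 (2 equiv), MeOH, 0 °C, argon; evaporate; then 9 (1.05 equiv), DMF, 0 °C → rt
Reagents that add atoms: none
Why: Base-mediated methanolysis of the three aryl acetates should release the triol directly as its phenoxide, in which O4 (para to the C1 ketone) is the only oxygen not chelated to a carbonyl, so Williamson alkylation by the primary allylic bromide should go to O4, while the medium stays basic throughout, so the enol ether never meets a free acidic phenol and the phenoxide-deactivated ketone should not epimerise.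

Step 7
Reactants: 11 (R)-1-[4-{[(2E)-3,7-dimethylocta-2,6-dien-1-yl]oxy}-3-(1-ethoxyvinyl)-2,6-dihydroxy-5-methylphenyl]-2-methylbutan-1-one
Product: 12 (R)-1-[3-acetyl-4-{[(2E)-3,7-dimethylocta-2,6-dien-1-yl]oxy}-2,6-dihydroxy-5-methylphenyl]-2-methylbutan-1-one (CNP0106233.1)
Conditions: 0.5 M aq. HCl, THF, 0 °C, short reaction time
Reagents that add atoms: water, O
Why: Acid-catalysed enol ether hydrolysis (C-protonation, hemiketal, loss of ethanol) should be far faster than ionisation of the geranyl aryl ether in cold dilute acid, and it unveils the C5 acetyl between O4 and O6 without touching the stereocentre.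

**Compound list**

1 | (R)-2-methylbutanoic acid | CC[C@@H](C)C(=O)O | starting material
2 | (R)-2-methylbutanoyl chloride | CC[C@@H](C)C(=O)Cl | intermediate
3 | 2-methylphloroglucinol (2-methylbenzene-1,3,5-triol) | Cc1c(O)cc(O)cc1O | starting material
4 | (R)-2-methyl-1-(2,4,6-trihydroxy-3-methylphenyl)butan-1-one | CC[C@@H](C)C(=O)c1c(O)c(C)c(O)cc1O | intermediate
5 | (R)-1-(2,4,6-trihydroxy-3-iodo-5-methylphenyl)-2-methylbutan-1-one | CC[C@@H](C)C(=O)c1c(O)c(C)c(O)c(I)c1O | intermediate
6 | 2-iodo-4-methyl-6-[(2R)-2-methylbutanoyl]benzene-1,3,5-triyl triacetate | CC[C@@H](C)C(=O)c1c(OC(C)=O)c(C)c(OC(C)=O)c(I)c1OC(C)=O | intermediate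
7 | tributyl(1-ethoxyvinyl)stannane | CCCC[Sn](CCCC)(CCCC)C(=C)OCC | starting material
8 | 2-(1-ethoxyvinyl)-4-methyl-6-[(2R)-2-methylbutanoyl]benzene-1,3,5-triyl triacetate | CC[C@@H](C)C(=O)c1c(OC(C)=O)c(C)c(OC(C)=O)c(C(=C)OCC)c1OC(C)=O | intermediate
9 | geranyl bromide, (2E)-1-bromo-3,7-dimethylocta-2,6-diene | CC(C)=CCC/C(C)=C/CBr | starting material
10 | (R)-1-[3-(1-ethoxyvinyl)-2,4,6-trihydroxy-5-methylphenyl]-2-methylbutan-1-one (present in the flask as its potassium phenoxide) | CC[C@@H](C)C(=O)c1c(O)c(C)c(O)c(C(=C)OCC)c1O | intermediate
11 | (R)-1-[4-{[(2E)-3,7-dimethylocta-2,6-dien-1-yl]oxy}-3-(1-ethoxyvinyl)-2,6-dihydroxy-5-methylphenyl]-2-methylbutan-1-one | CC[C@@H](C)C(=O)c1c(O)c(C)c(OC/C=C(\C)CCC=C(C)C)c(C(=C)OCC)c1O | intermediate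
12 | (R)-1-[3-acetyl-4-{[(2E)-3,7-dimethylocta-2,6-dien-1-yl]oxy}-2,6-dihydroxy-5-methylphenyl]-2-methylbutan-1-one | CC[C@@H](C)C(=O)c1c(O)c(C)c(OC/C=C(\C)CCC=C(C)C)c(C(C)=O)c1O | target

**Summary**

Total step count: 7. Longest linear sequence: 7 steps (1 → 2 → 4 → 5 → 6 → 8 → 11 → 12).

Steps most likely to fail:

Step 5. Transmetalation to an arylpalladium iodide flanked by two acetoxy groups may be slow, so that reductive loss of iodine and homocoupling of the stannane overtake the cross-coupling. The fallback sets out from 6 and returns at 8, replacing tin by zinc in a Negishi coupling. Ethyl vinyl ether is deprotonated at the alpha carbon with t-BuLi in THF (−78 → 0 °C) to give (1-ethoxyvinyl)lithium F1. ZnCl2 converts this into (1-ethoxyvinyl)zinc chloride F2, which is coupled with 6 under Pd(PPh3)4 in THF at rt to 40 °C. The zinc reagent transmetalates much faster than the stannane and should tolerate the aryl acetates and the hindered ketone; the product is 8.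

Step 6. After the acetates are removed, the ambident phenoxide may be alkylated at a ring carbon with loss of aromaticity or alkylated twice. Alternatively, adventitious acid may hydrolyse the enol ether before O4 is capped, which would erase the difference between O2 and O4. The fallback sets out from 8 and returns at 11, replacing the phenoxide alkylation by a Mitsunobu etherification. Compound 8 is deacetylated with K2CO3 in MeOH, the solution is brought to pH 7 with cold phosphate buffer, and triol 10 is extracted and used at once with geraniol, PPh3 and diisopropyl azodicarboxylate in THF at 0 °C. The Mitsunobu reaction engages only the most acidic, non-chelated hydroxyl (O4) and offers no free allyl electrophile for C-alkylation. It delivers 11 and forms no compound outside the list (F0).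

Step 2. The enantiomeric purity may erode through ketene formation from the acyl chloride or enolisation of the AlCl3-bound ketone, and a second acylation may occur at the other free ring carbon. The fallback sets out from 3 and 2 and returns at 4, building the ketone from an aryllithium and a Weinreb amide. Compound 3 is treated with chloromethyl methyl ether and i-Pr2NEt in CH2Cl2 to give 1,3,5-tris(methoxymethoxy)-2-methylbenzene F3. Compound 2 with N,O-dimethylhydroxylamine hydrochloride and pyridine gives (R)-N-methoxy-N,2-dimethylbutanamide F4. n-BuLi in THF at 0 °C lithiates F3 at a ring carbon between two methoxymethoxy groups to give [2,4,6-tris(methoxymethoxy)-3-methylphenyl]lithium F5. This adds once to F4 and gives, after NH4Cl work-up, (R)-2-methyl-1-[2,4,6-tris(methoxymethoxy)-3-methylphenyl]butan-1-one F6. HCl in MeOH at rt removes the three acetals and gives 4.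

Further compounds
F1 | step 5 | (1-ethoxyvinyl)lithium | [Li]C(=C)OCC
F2 | step 5 | (1-ethoxyvinyl)zinc chloride | Cl[Zn]C(=C)OCC
F0 | step 6 | none | none
F3 | step 2 | 1,3,5-tris(methoxymethoxy)-2-methylbenzene | Cc1c(OCOC)cc(OCOC)cc1OCOC
F4 | step 2 | (R)-N-methoxy-N,2-dimethylbutanamide | CC[C@@H](C)C(=O)N(C)OC
F5 | step 2 | [2,4,6-tris(methoxymethoxy)-3-methylphenyl]lithium | [Li]c1c(OCOC)cc(OCOC)c(C)c1OCOC
F6 | step 2 | (R)-2-methyl-1-[2,4,6-tris(methoxymethoxy)-3-methylphenyl]butan-1-one | CC[C@@H](C)C(=O)c1c(OCOC)c(C)c(OCOC)cc1OCOC
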